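**Strategy.** The 1,4-dioxane ring is not made by etherification of a catechol. Its aryl ether bond O1–C8a starts as a C–C bond. In a (2S)-2-methyl-2,3-dihydrobenzofuran-3-yl hydroperoxide the future C2 is bonded directly to C8a. A Hock (Criegee-type) 1,2-aryl shift of the electron-rich, ortho-oxygenated C8a inserts O1 between C8a and C2 and enlarges the five-membered dihydrofuran ring to the six-membered dioxane ring. This fixes which oxygen of the unsymmetrical 3-methoxycatechol unit carries CH(CH3) (O4, next to OCH3) and keeps the lactate-derived C3 centre. The anomeric C2 then takes up the trimethoxyphenyl group anti to the methyl group, and a Heck reaction adds the enal.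

Key step: step 6

Remark: the benzodioxane atoms are labelled O1–C2(aryl)–C3(CH3)–O4–C4a–C5(OCH3)–C6–C7(side chain)–C8–C8a throughout. The carbinol, peroxide and anomeric centres of 6, 7, 8, 9 and 11 are carried as epimer mixtures, because this carbon becomes planar again in step 7; their SMILES leave it undefined.

**Step 1**
Reactants: 1 4-bromo-2-methoxyphenol
Product: 2 4-bromo-2-iodo-6-methoxyphenol
Conditions: NIS, TsOH (cat.), MeCN, rt
Reagents that add atoms: N-iodosuccinimide O=C1CCC(=O)N1I
Why: Electrophilic aromatic iodination, in which the free phenol directs to its only open ortho position (para is blocked by Br), as in the iodination of vanillin to 5-iodovanillin.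

**Step 2**
Reactants: 2 4-bromo-2-iodo-6-methoxyphenol; 3 methyl (R)-lactate
Product: 4 methyl (2S)-2-(4-bromo-2-iodo-6-methoxyphenoxy)propanoate
Conditions: PPh3, DIAD, THF, 0 °C → rt
Reagents that add atoms: none
Why: Mitsunobu etherification of the acidic phenol with the secondary lactate alcohol is an SN2 process with inversion, so the (R)-lactate should give the (S)-aryloxypropanoate whose stereocentre becomes C3 of the target.

**Step 3**
Reactants: 4 methyl (2S)-2-(4-bromo-2-iodo-6-methoxyphenoxy)propanoate
Product: 5 (2S)-2-(4-bromo-2-iodo-6-methoxyphenoxy)propanal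
Conditions: DIBAL-H (1.1 equiv), CH2Cl2, −78 °C; Rochelle salt
Reagents that add atoms: none
Why: DIBAL-H half-reduction of an α-aryloxy methyl ester at −78 °C stops at the aldehyde through the stable aluminium hemiacetal; the aryl halides are inert, and cold work-up with immediate use should keep the α-stereocentre.

**Step 4**
Reactants: 5 (2S)-2-(4-bromo-2-iodo-6-methoxyphenoxy)propanal
Product: 6 (2S,3RS)-5-bromo-7-methoxy-2-methyl-2,3-dihydro-1-benzofuran-3-ol
Conditions: CrCl2 (4 equiv), NiCl2 (2 mol %), DMF, rt
Reagents that add atoms: none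
Why: Intramolecular Nozaki–Hiyama–Kishi reaction: nickel inserts into C–I far faster than into C–Br, and the arylchromium(III) species adds 5-exo-trig to the aldehyde under neutral conditions that should not epimerise the CH(CH3) centre; the new carbinol centre forms without control, which does not matter.

**Step 5**
Reactants: 6 (2S,3RS)-5-bromo-7-methoxy-2-methyl-2,3-dihydro-1-benzofuran-3-ol
Product: 7 (2S,3RS)-5-bromo-3-hydroperoxy-7-methoxy-2-methyl-2,3-dihydro-1-benzofuran
Conditions: 50% aq. H2O2 (large excess), H2SO4 (cat.), Et2O, 0 °C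
Reagents that add atoms: hydrogen peroxide OO
Why: Acid-catalysed perhydrolysis (SN1) of a benzylic alcohol whose cation is stabilised by the ortho ring oxygen; the large excess of H2O2 at 0 °C should capture the cation faster than it loses H-2 to give the benzofuran, and the CH(CH3) centre is not touched.

**Step 6**
Reactants: 7 (2S,3RS)-5-bromo-3-hydroperoxy-7-methoxy-2-methyl-2,3-dihydro-1-benzofuran
Product: 9 (2RS,3S)-7-bromo-5-methoxy-3-methyl-2,3-dihydro-1,4-benzodioxin-2-yl acetate, via lactol 8 (not isolated)
Conditions: BF3·OEt2 (0.2 equiv), CH2Cl2, −30 → 0 °C; then Ac2O, pyridine, DMAP (cat.), 0 °C → rt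
Reagents that add atoms: acetic anhydride CC(=O)OC(C)=O
Why: BF3 activates the terminal peroxide oxygen, and as the O–O bond heterolyses the aryl carbon C8a shifts from the carbinol carbon to the proximal oxygen through a phenonium-like transition state; this inserts O1 into the C8a–C2 bond and leaves an O1-stabilised oxocarbenium ion at C2, which recombines with hydroxide to lactol 8 and is then acetylated. This is the Hock rearrangement of a benzylic hydroperoxide (a Criegee-type 1,2-shift to electron-deficient oxygen), the reaction type of the cumene process and of the acid-induced ring enlargement of 1-tetralyl hydroperoxide to the aryl hemiacetal. No ring is closed: the five-membered dihydrofuran ring (O4, C3, C2, C8a, C4a) becomes the six-membered 1,4-dioxane ring by the 1,2-shift. C3 is not a migration terminus and should stay S, while the acetal centre C2 forms as an anomer mixture and is flattened again in step 7. The step needs aryl migration in preference to migration of the CH(CH3) carbon or of hydride, and in preference to loss of H-3 from the cation; the ortho oxygen O4 gives the aryl group an anisyl-type migratory aptitude, whereas the lone pair on the oxygen of the CH(CH3) carbon is tied up in the arene, and catalytic Lewis acid at low temperature should disfavour elimination.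

**Step 7**
Reactants: 9 (2RS,3S)-7-bromo-5-methoxy-3-methyl-2,3-dihydro-1,4-benzodioxin-2-yl acetate; 10 (3,4,5-trimethoxyphenyl)magnesium bromide
Product: 12 (2S,3S)-7-bromo-5-methoxy-3-methyl-2-(3,4,5-trimethoxyphenyl)-2,3-dihydro-1,4-benzodioxine, via α-bromo ether 11 (not isolated)
Conditions: TMSBr, CH2Cl2, 0 °C, evaporate; then 10, THF, −78 → 0 °C
Reagents that add atoms: bromotrimethylsilane C[Si](C)(C)Br (its bromine is in 11 only and leaves again)
Why: The anomeric acetate gives the α-bromo ether, which couples with the aryl Grignard reagent through an oxocarbenium ion pair (classical α-halo ether–Grignard coupling, cf. 2,3-dichlorotetrahydropyran giving mainly trans-2-substituted products); the aryl group should enter anti to the C3 methyl group, which sets C2 as S in the more stable trans-diequatorial ring.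

**Step 8**
Reactants: 12 (2S,3S)-7-bromo-5-methoxy-3-methyl-2-(3,4,5-trimethoxyphenyl)-2,3-dihydro-1,4-benzodioxine; 13 acrolein diethyl acetal
Product: 15 (E)-3-[(2S,3S)-5-methoxy-3-methyl-2-(3,4,5-trimethoxyphenyl)-2,3-dihydro-1,4-benzodioxin-7-yl]prop-2-enal, via enal diethyl acetal 14 (not isolated)
Conditions: Pd(OAc)2 (3 mol %), nBu4NOAc, K2CO3, KCl, DMF, 90 °C; then 2 M HCl, rt
Reagents that add atoms: water O
Why: Heck reaction of the aryl bromide with the acrolein acetal under ligand-free ammonium-salt conditions should give the (E)-cinnamaldehyde acetal by syn insertion and syn β-hydride elimination away from the acetal carbon, and dilute acid unmasks the enal without affecting the benzodioxane or its stereocentres.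

**Compound list**
1 | 4-bromo-2-methoxyphenol | COc1cc(Br)ccc1O | starting material
2 | 4-bromo-2-iodo-6-methoxyphenol | COc1cc(Br)cc(I)c1O | intermediate
3 | methyl (R)-lactate, methyl (2R)-2-hydroxypropanoate | C[C@@H](O)C(=O)OC | starting material
4 | methyl (2S)-2-(4-bromo-2-iodo-6-methoxyphenoxy)propanoate | C[C@H](Oc1c(I)cc(Br)cc1OC)C(=O)OC | intermediate
5 | (2S)-2-(4-bromo-2-iodo-6-methoxyphenoxy)propanal | C[C@H](Oc1c(I)cc(Br)cc1OC)C=O | intermediate
6 | (2S,3RS)-5-bromo-7-methoxy-2-methyl-2,3-dihydro-1-benzofuran-3-ol | C[C@@H]1Oc2c(OC)cc(Br)cc2C1O | intermediate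
7 | (2S,3RS)-5-bromo-3-hydroperoxy-7-methoxy-2-methyl-2,3-dihydro-1-benzofuran | C[C@@H]1Oc2c(OC)cc(Br)cc2C1OO | intermediate
8 | (2RS,3S)-7-bromo-5-methoxy-3-methyl-2,3-dihydro-1,4-benzodioxin-2-ol (lactol) | C[C@@H]1Oc2c(OC)cc(Br)cc2OC1O | intermediate (not isolated)
9 | (2RS,3S)-7-bromo-5-methoxy-3-methyl-2,3-dihydro-1,4-benzodioxin-2-yl acetate | C[C@@H]1Oc2c(OC)cc(Br)cc2OC1OC(C)=O | intermediate
10 | (3,4,5-trimethoxyphenyl)magnesium bromide, THF solution | COc1cc([Mg]Br)cc(OC)c1OC | starting material
11 | (2RS,3S)-2,7-dibromo-5-methoxy-3-methyl-2,3-dihydro-1,4-benzodioxine (α-bromo ether) | C[C@@H]1Oc2c(OC)cc(Br)cc2OC1Br | intermediate (not isolated)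
12 | (2S,3S)-7-bromo-5-methoxy-3-methyl-2-(3,4,5-trimethoxyphenyl)-2,3-dihydro-1,4-benzodioxine | COc1cc([C@@H]2Oc3cc(Br)cc(OC)c3O[C@H]2C)cc(OC)c1OC | intermediate
13 | acrolein diethyl acetal, 3,3-diethoxyprop-1-ene | C=CC(OCC)OCC | starting material
14 | (2S,3S)-7-[(E)-3,3-diethoxyprop-1-enyl]-5-methoxy-3-methyl-2-(3,4,5-trimethoxyphenyl)-2,3-dihydro-1,4-benzodioxine | COc1cc([C@@H]2Oc3cc(/C=C/C(OCC)OCC)cc(OC)c3O[C@H]2C)cc(OC)c1OC | intermediate (not isolated)
15 | (E)-3-[(2S,3S)-5-methoxy-3-methyl-2-(3,4,5-trimethoxyphenyl)-2,3-dihydro-1,4-benzodioxin-7-yl]prop-2-enal (numbering as for 12) | COc1cc([C@@H]2Oc3cc(/C=C/C=O)cc(OC)c3O[C@H]2C)cc(OC)c1OC | target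

Total step count: 8. Longest linear sequence: 8 steps (from 1).

**Steps most likely to fail**

Step 6. The wrong group may migrate (the CH(CH3) carbon or hydride instead of the aryl carbon), or the oxocarbenium ion may lose H-3, which would racemise C3 through the enol ether. The fallback performs the same oxygen insertion at the ketone level and sets out from alcohol 6. Dess–Martin periodinane (NaHCO3, CH2Cl2, 0 °C) should give (2S)-5-bromo-7-methoxy-2-methyl-1-benzofuran-3(2H)-one F1. Because its α-centre is prone to enolisation, F1 is oxidised at once under buffered Baeyer–Villiger conditions (CF3CO3H, Na2HPO4, CH2Cl2, 0 °C; aryl migration as with 1-indanones and chroman-4-ones) to (3S)-7-bromo-5-methoxy-3-methyl-2,3-dihydro-1,4-benzodioxin-2-one F2. DIBAL-H (CH2Cl2, −78 °C) reduces F2 to lactol 8, which is acetylated (Ac2O, pyridine) to 9, where the route continues with step 7.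

Step 5. The benzylic cation may aromatise by loss of H-2 to the benzofuran instead of being captured by hydrogen peroxide. The fallback sets out from alcohol 6 and activates it under base. Cl3CCN with catalytic DBU (CH2Cl2, 0 °C) should give (2S)-5-bromo-7-methoxy-2-methyl-2,3-dihydro-1-benzofuran-3-yl 2,2,2-trichloroacetimidate F3. Perhydrolysis of F3 with ethereal anhydrous H2O2 and catalytic TMSOTf at −40 °C, where a much weaker acid and lower temperature suffice, returns to hydroperoxide 7.

Step 7. Facial selectivity may be poor (cis isomer), or the α-bromo ether may undergo β-elimination to the 1,4-benzodioxin. The fallback sets out from acetate 9 and uses a Friedel–Crafts arylation. With 2,6-dimethoxyphenol and BF3·OEt2 (CH2Cl2, −20 → 0 °C) the phenol should attack the oxocarbenium ion through its para carbon to give 4-[(2S,3S)-7-bromo-5-methoxy-3-methyl-2,3-dihydro-1,4-benzodioxin-2-yl]-2,6-dimethoxyphenol F4. Any cis isomer of F4 can be equilibrated with acid to the trans isomer through the p-hydroxybenzyl cation. O-Methylation (MeI, K2CO3, acetone) returns to 12.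

Further compounds
F1 | step 6 | (2S)-5-bromo-7-methoxy-2-methyl-1-benzofuran-3(2H)-one | C[C@@H]1Oc2c(OC)cc(Br)cc2C1=O
F2 | step 6 | (3S)-7-bromo-5-methoxy-3-methyl-2,3-dihydro-1,4-benzodioxin-2-one | C[C@@H]1Oc2c(OC)cc(Br)cc2OC1=O
F3 | step 5 | (2S)-5-bromo-7-methoxy-2-methyl-2,3-dihydro-1-benzofuran-3-yl 2,2,2-trichloroacetimidate | C[C@@H]1Oc2c(OC)cc(Br)cc2C1OC(=N)C(Cl)(Cl)Cl
F4 | step 7 | 4-[(2S,3S)-7-bromo-5-methoxy-3-methyl-2,3-dihydro-1,4-benzodioxin-2-yl]-2,6-dimethoxyphenol | COc1cc([C@@H]2Oc3cc(Br)cc(OC)c3O[C@H]2C)cc(OC)c1O
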